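## Retrosynthetic overview
1. Target **15** comes from tetra-O-benzyl ether **14** by global hydrogenolysis. **14** comes from diaryl carbinol **13** by Friedel–Crafts closure of the C1–C8a bond. This is the only new ring and the last one formed, trans to C2.
2. **13** comes from aldehyde **11** plus an aryl Grignard. **11** comes from oxidative cleavage of the propenyl group of **10**.
3. Key step: an Ireland–Claisen [3,3] rearrangement of ester **7** forms the C8–C8′ bond and sets both contiguous stereocenters by transfer from the carbinol of (S)-allylic alcohol **3**. The carbinol carbon is lost as the propenyl alkene, which is cleaved later.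
4. **3** comes from (S)-but-3-en-2-ol (**1**) by cross-metathesis. The acid **6** comes from dihydroferulic acid (**4**).

Assumptions: enantiopure (S)-but-3-en-2-ol, dihydroferulic acid and aryl bromide **12** are purchasable. Benzyl is the global O-protecting group. The Friedel–Crafts step gives mainly the 1,2-trans isomer, and any minor cis isomer is removed chromatographically.

## Route

**Step 1**
Reactants: **1** (S)-but-3-en-2-ol; **2** allyl benzyl ether (3 equiv)
Product: **3** (2S,3E)-5-(benzyloxy)pent-3-en-2-ol
Conditions: Hoveyda–Grubbs II (5 mol%), CH2Cl2, 40 °C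
Reagents that add atoms: none (ethylene is lost)
Why: Cross-metathesis joins the two terminal alkenes to give the E-disubstituted alkene, and excess **2** suppresses homodimerisation of **1**. The carbinol stereocenter is untouched.

**Step 2**
Reactants: **4** 3-(4-hydroxy-3-methoxyphenyl)propanoic acid
Product: **5** benzyl 3-[4-(benzyloxy)-3-methoxyphenyl]propanoate
Conditions: BnBr (2.3 equiv), K2CO3, DMF, rt
Reagents that add atoms: benzyl bromide, BrCc1ccccc1
Why: Williamson O-benzylation protects both the phenol and the carboxylate.

**Step 3**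
Reactants: **5**
Product: **6** 3-[4-(benzyloxy)-3-methoxyphenyl]propanoic acid
Conditions: LiOH, THF/MeOH/H2O, rt
Reagents that add atoms: lithium hydroxide, [Li+].[OH-] (its oxygen ends up in the carboxylic acid)
Why: Saponification cleaves the benzyl ester, and the aryl benzyl ether is stable to base.

**Step 4**
Reactants: **3**; **6**
Product: **7** (2S,3E)-5-(benzyloxy)pent-3-en-2-yl 3-[4-(benzyloxy)-3-methoxyphenyl]propanoate
Conditions: DCC, DMAP, CH2Cl2, 0 °C to rt
Reagents that add atoms: none
Why: Steglich esterification of a secondary alcohol leaves the stereocenter intact.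

**Step 5**
Reactants: **7**
Product: **8** (2R,3R,4E)-3-[(benzyloxy)methyl]-2-[4-(benzyloxy)-3-methoxybenzyl]hex-4-enoic acid
Conditions: LDA, THF, –78 °C; TMSCl; –78 °C to rt; then 1 M HCl
Reagents that add atoms: none (the TMS group is transient as a silyl ketene acetal and silyl ester, and is removed on workup)
Why: This is the Ireland–Claisen [3,3] rearrangement. LDA/THF without HMPA puts the CH2Ar group cis to the O-allyl group. The chair transition state has the E-alkene and the equatorial methyl, so the (S)-carbinol transfers suprafacially to the like (8R,8′R) pair and a new E-propenyl group.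

**Step 6**
Reactants: **8**
Product: **9** (2R,3R,4E)-3-[(benzyloxy)methyl]-2-[4-(benzyloxy)-3-methoxybenzyl]hex-4-en-1-ol
Conditions: LiAlH4, THF, 0 °C to rt
Reagents that add atoms: none
Why: LiAlH4 reduces the acid to the primary alcohol and leaves the alkene and the benzyl ethers alone. BH3 is avoided because it would hydroborate the alkene.

**Step 7**
Reactants: **9**
Product: **10** (2R,3R,4E)-1-(benzyloxy)-3-[(benzyloxy)methyl]-2-[4-(benzyloxy)-3-methoxybenzyl]hex-4-ene
Conditions: NaH, BnBr, TBAI (cat.), THF/DMF, 0 °C to rt
Reagents that add atoms: benzyl bromide, BrCc1ccccc1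
Why: Williamson benzylation blocks C9–OH so that it cannot trap the benzylic cation later as a tetrahydrofuran.

**Step 8**
Reactants: **10**
Product: **11** (2R,3R)-2,3-bis[(benzyloxy)methyl]-4-[4-(benzyloxy)-3-methoxyphenyl]butanal
Conditions: OsO4 (cat.), NaIO4, 2,6-lutidine, dioxane/H2O, rt
Reagents that add atoms: sodium periodate, [Na+].[O-]I(=O)(=O)=O (supplies the carbonyl oxygen)
Why: Lemieux–Johnson cleavage of the propenyl alkene gives the aldehyde at C7′. It is chosen over ozone to spare the electron-rich arene, and the buffered conditions limit epimerisation at C8′.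

**Step 9**
Reactants: **11**; **12** 1-(benzyloxy)-4-bromo-2-methoxybenzene, used as its Grignard reagent
Product: **13** 1-[4-(benzyloxy)-3-methoxyphenyl]-2,3-bis[(benzyloxy)methyl]-4-[4-(benzyloxy)-3-methoxyphenyl]butan-1-ol, (2R,3R), C1 epimeric mixture
Conditions: **12**, Mg, THF (ArMgBr); add **11**, THF, –78 °C to 0 °C; aq. NH4Cl
Reagents that add atoms: 4-(benzyloxy)-3-methoxyphenylmagnesium bromide, COc1cc([Mg]Br)ccc1OCc1ccccc1
Why: Grignard 1,2-addition to the aldehyde forms C7′–ArB. The new carbinol configuration is irrelevant because it is ionised in the next step.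

**Step 10**
Reactants: **13**
Product: **14** (1S,2R,3R)-7-(benzyloxy)-1-[4-(benzyloxy)-3-methoxyphenyl]-2,3-bis[(benzyloxy)methyl]-6-methoxy-1,2,3,4-tetrahydronaphthalene
Conditions: TFA, CH2Cl2, 0 °C
Reagents that add atoms: none (water is lost)
Why: This is an intramolecular Friedel–Crafts benzylation. The stabilised diaryl-type cation at C7′ is attacked by ring A at the carbon para to OMe. The aryl group goes trans to the C2 substituent, which avoids A1,2 strain, giving the all-trans 1S configuration under control of the existing (2R,3R) centers.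

**Step 11**
Reactants: **14**
Product: **15** (+)-isolariciresinol
Conditions: H2 (1 atm), 10% Pd/C, EtOAc/EtOH, rt
Reagents that add atoms: none (only hydrogen is added)
Why: Hydrogenolysis removes all four benzyl ethers and leaves the saturated stereocenters untouched.

## Compound list
1 | (S)-but-3-en-2-ol | C=C[C@H](C)O | starting material
2 | allyl benzyl ether | C=CCOCc1ccccc1 | starting material
3 | (2S,3E)-5-(benzyloxy)pent-3-en-2-ol | C[C@H](O)/C=C/COCc1ccccc1 | intermediate
4 | 3-(4-hydroxy-3-methoxyphenyl)propanoic acid | COc1cc(CCC(=O)O)ccc1O | starting material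
5 | benzyl 3-[4-(benzyloxy)-3-methoxyphenyl]propanoate | COc1cc(CCC(=O)OCc2ccccc2)ccc1OCc1ccccc1 | intermediate
6 | 3-[4-(benzyloxy)-3-methoxyphenyl]propanoic acid | COc1cc(CCC(=O)O)ccc1OCc1ccccc1 | intermediate
7 | allylic ester (Claisen substrate) | C[C@@H](/C=C/COCc1ccccc1)OC(=O)CCc1ccc(OCc2ccccc2)c(OC)c1 | intermediate
8 | (2R,3R,4E)-Claisen acid | C/C=C/[C@@H](COCc1ccccc1)[C@@H](Cc1ccc(OCc2ccccc2)c(OC)c1)C(=O)O | intermediate
9 | (2R,3R,4E)-primary alcohol | C/C=C/[C@@H](COCc1ccccc1)[C@@H](Cc1ccc(OCc2ccccc2)c(OC)c1)CO | intermediate
10 | tribenzyl ether alkene | C/C=C/[C@@H](COCc1ccccc1)[C@@H](Cc1ccc(OCc2ccccc2)c(OC)c1)COCc1ccccc1 | intermediate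
11 | (2R,3R)-aldehyde | O=C[C@@H](COCc1ccccc1)[C@@H](Cc1ccc(OCc2ccccc2)c(OC)c1)COCc1ccccc1 | intermediate
12 | 1-(benzyloxy)-4-bromo-2-methoxybenzene | COc1cc(Br)ccc1OCc1ccccc1 | starting material
13 | diaryl carbinol (C1 epimers) | OC(c1ccc(OCc2ccccc2)c(OC)c1)[C@@H](COCc1ccccc1)[C@@H](Cc1ccc(OCc2ccccc2)c(OC)c1)COCc1ccccc1 | intermediate
14 | tetra-O-benzyl isolariciresinol | COc1cc([C@H]2c3cc(OCc4ccccc4)c(OC)cc3C[C@@H](COCc5ccccc5)[C@@H]2COCc6ccccc6)ccc1OCc7ccccc7 | intermediate
15 | (+)-isolariciresinol | COc1cc([C@H]2c3cc(O)c(OC)cc3C[C@@H](CO)[C@@H]2CO)ccc1O | target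

Atom check: **15** is C20H24O6, matching isolariciresinol. Hydrogenolysis removes four benzyl groups from **14** (C48H48O6).

Total steps: 11. Longest linear sequence: 10 steps (**4** → **6** → **7** → **8** → **9** → **10** → **11** → **13** → **14** → **15**, counting steps 2–11).

## Three steps most likely to fail
1. **Step 10, Friedel–Crafts closure.** The risks are a cis/trans mixture at C1, or trapping of the cation by the C9 benzyl ether to give a tetrahydrofuran. Fallback: take acid **8** through an aldehyde-acid, add ArMgBr so that the hydroxy-acid lactonises, cyclise that 7′-aryl γ-lactone with TFA to the aryltetralin lactone (the α-conidendrin type), then reduce with LiAlH4 and hydrogenolyse.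
2. **Step 5, Ireland–Claisen.** Enolate geometry, diastereoselectivity, or competing side reactions of the lithium enolate could erode the (2R,3R) outcome. Fallback: Johnson–Claisen of **3** with MeC(OEt)3 to fix C8′, then anti-selective α-benzylation of the resulting ester enolate with the aryl-methyl bromide to set C8.
3. **Steps 8–9, the α-stereogenic, β-alkoxy aldehyde.** It may epimerise or eliminate BnOH. Fallback: stop at free alcohol **9**, cleave the alkene to the configurationally stable lactol, open it with excess ArMgBr, then benzylate the resulting diol and cyclise as in step 10.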